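**Retrosynthetic overview**
- Kukoamine A (16) is N1,N12-bis(dihydrocaffeoyl)spermine: an acyclic tetra-aza chain whose only rings are the two terminal catechol (3,4-dihydroxyphenyl) benzene rings; it has no stereocentre.
- The strategy rests on this feature: the two secondary amine nitrogens N4 and N9 sit at the two ends of the same C5–C8 tetramethylene chain, and a twofold axis passes through the C6–C7 bond. The N4–C5 and C8–N9 bonds are therefore cut together, giving 1,4-dibromobutane (10) and two copies of the nosyl-activated arm 9.
- Arm 9 is the amide of ketal-protected dihydrocaffeic acid 4 with mono-nosylated propane-1,3-diamine 7.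
- No skeletal ring is formed. The two protective 2,2-dimethyl-1,3-benzodioxole rings are closed in step 2 and opened in step 8, after thiolate removal of the nosyl groups in step 7.

Key step: step 6

Remark: kukoamine A is listed as the neutral free base; step 8 delivers it as its bis(trifluoroacetate) salt, the form in which this air-sensitive catechol polyamine is best kept.

**Route**

Step 1
Reactants: 1 dihydrocaffeic acid, 3-(3,4-dihydroxyphenyl)propanoic acid
Product: 2 methyl 3-(3,4-dihydroxyphenyl)propanoate
Conditions: MeOH, H2SO4 (cat.), reflux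
Reagents that add atoms: methanol, CO
Why: Fischer esterification in methanol as solvent should drive the equilibrium to the methyl ester and mask the acid, which would otherwise interfere with the ketalisation of step 2.

Step 2
Reactants: 2 methyl 3-(3,4-dihydroxyphenyl)propanoate
Product: 3 methyl 3-(2,2-dimethyl-1,3-benzodioxol-5-yl)propanoate
Conditions: 2,2-dimethoxypropane, TsOH·H2O (cat.), toluene, reflux, Soxhlet with 4 Å molecular sieves
Reagents that add atoms: 2,2-dimethoxypropane, COC(C)(C)OC
Why: Acid-catalysed transketalisation of the catechol with 2,2-dimethoxypropane should close the five-membered dioxole ring, the equilibrium being pulled over by trapping the released methanol on the sieves.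

Step 3
Reactants: 3 methyl 3-(2,2-dimethyl-1,3-benzodioxol-5-yl)propanoate
Product: 4 3-(2,2-dimethyl-1,3-benzodioxol-5-yl)propanoic acid
Conditions: LiOH·H2O, THF/H2O, rt; then cold 1 M HCl to pH 3
Reagents that add atoms: lithium hydroxide, [Li+].[OH-]
Why: Saponification of the methyl ester by hydroxide should be clean because the catechol ketal is inert to base and survives a brief cold acidification.

Step 4
Reactants: 5 propane-1,3-diamine; 6 2-nitrobenzenesulfonyl chloride
Product: 7 N-(3-aminopropyl)-2-nitrobenzenesulfonamide
Conditions: 5 (6 equiv), CH2Cl2, 0 °C, slow addition of 6; aqueous wash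
Reagents that add atoms: none
Why: Sulfonamide formation from a sulfonyl chloride and a primary amine: with the symmetric diamine in large excess each molecule of 6 should meet an unreacted diamine, so the mono-sulfonamide dominates and the excess diamine takes up the HCl.

Step 5
Reactants: 4 3-(2,2-dimethyl-1,3-benzodioxol-5-yl)propanoic acid; 7 N-(3-aminopropyl)-2-nitrobenzenesulfonamide
Product: 9 N-[3-(2-nitrophenylsulfonamido)propyl]-3-(2,2-dimethyl-1,3-benzodioxol-5-yl)propanamide, via acyl imidazolide 8 (not isolated)
Conditions: CDI, THF, rt (CO2 evolution); then 7, rt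
Reagents that add atoms: 1,1'-carbonyldiimidazole, O=C(n1ccnc1)n1ccnc1 (its imidazole is carried only in intermediate 8)
Why: Carbonyldiimidazole amide coupling: the acid is converted into acyl imidazolide 8 with loss of CO2, and the primary amine of 7, far more nucleophilic than its sulfonamide N–H, should acylate selectively to the secondary amide.

Step 6
Reactants: 9 N-[3-(2-nitrophenylsulfonamido)propyl]-3-(2,2-dimethyl-1,3-benzodioxol-5-yl)propanamide (2.1 equiv); 10 1,4-dibromobutane (1.0 equiv)
Product: 12 N4,N9-bis(2-nitrophenylsulfonyl)kukoamine A bis(acetonide), via 4-bromobutyl sulfonamide 11 (not isolated)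
Conditions: K2CO3, n-Bu4NI (cat.), DMF, 60 °C
Reagents that add atoms: none
Why: K2CO3 in DMF removes only the 2-nitrobenzenesulfonamide proton of 9, and the nitrogen anion displaces bromide from 10 by SN2 to give 11, whose remaining bromide is displaced in the same way by a second anion, so that the N4–C5 and C8–N9 bonds of the spermine chain are both formed in one flask. The closest known reaction type is the Fukuyama alkylation of nosylamides with primary alkyl halides, run here in two directions on one dielectrophile. No ring is closed and no stereocentre is created. The step needs chemoselectivity between the sulfonamide N–H and the secondary amide N–H, which their acidity gap of many pKa units secures because carbonate cannot ionise the amide. It also needs each nitrogen to be alkylated once only, which the nosyl group secures because the N,N-dialkyl sulfonamide has no N–H left and is not nucleophilic; for the same reason 11 cannot close onto its own nitrogen to a pyrrolidinium ring. The ketals keep the catechols out of reach of base and alkylating agent, and the slight excess of 9 with catalytic iodide (Finkelstein exchange in the flask) should carry both ends to completion.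

Step 7
Reactants: 12 N4,N9-bis(2-nitrophenylsulfonyl)kukoamine A bis(acetonide)
Product: 14 kukoamine A bis(acetonide), via mono-nosyl diamine 13 (not isolated)
Conditions: PhSH, K2CO3, DMF, rt, Ar
Reagents that add atoms: none
Why: Fukuyama nosyl cleavage: thiophenolate adds at the sulfonyl-bearing carbon of each 2-nitrophenyl ring (nucleophilic aromatic substitution through a Meisenheimer adduct), and collapse with loss of SO2 should release each secondary amine while amides and ketals stay untouched.

Step 8
Reactants: 14 kukoamine A bis(acetonide)
Product: 16 kukoamine A, via mono-acetonide 15 (not isolated)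
Conditions: TFA/H2O (9:1), rt, Ar; evaporate, lyophilise (bis(trifluoroacetate) salt)
Reagents that add atoms: none
Why: Acid-catalysed ketal hydrolysis: each benzodioxole should open through an oxocarbenium ion that water turns into acetone and the free catechol, while the amides and the protonated amines are inert to aqueous TFA at room temperature and exclusion of air guards the catechols against quinone formation.

**Compound list**
1 | dihydrocaffeic acid, 3-(3,4-dihydroxyphenyl)propanoic acid | O=C(O)CCc1ccc(O)c(O)c1 | starting material
2 | methyl 3-(3,4-dihydroxyphenyl)propanoate | COC(=O)CCc1ccc(O)c(O)c1 | intermediate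
3 | methyl 3-(2,2-dimethyl-1,3-benzodioxol-5-yl)propanoate | COC(=O)CCc1ccc2OC(C)(C)Oc2c1 | intermediate
4 | 3-(2,2-dimethyl-1,3-benzodioxol-5-yl)propanoic acid | CC1(C)Oc2ccc(CCC(=O)O)cc2O1 | intermediate
5 | propane-1,3-diamine | NCCCN | starting material
6 | 2-nitrobenzenesulfonyl chloride | O=S(=O)(Cl)c1ccccc1[N+](=O)[O-] | starting material
7 | N-(3-aminopropyl)-2-nitrobenzenesulfonamide | NCCCNS(=O)(=O)c1ccccc1[N+](=O)[O-] | intermediate
8 | 1-[3-(2,2-dimethyl-1,3-benzodioxol-5-yl)propanoyl]-1H-imidazole (acyl imidazolide, not isolated) | CC1(C)Oc2ccc(CCC(=O)n3ccnc3)cc2O1 | intermediate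
9 | N-[3-(2-nitrophenylsulfonamido)propyl]-3-(2,2-dimethyl-1,3-benzodioxol-5-yl)propanamide | CC1(C)Oc2ccc(CCC(=O)NCCCNS(=O)(=O)c3ccccc3[N+](=O)[O-])cc2O1 | intermediate
10 | 1,4-dibromobutane | BrCCCCBr | starting material
11 | N-{3-[N-(4-bromobutyl)-2-nitrophenylsulfonamido]propyl}-3-(2,2-dimethyl-1,3-benzodioxol-5-yl)propanamide (not isolated) | CC1(C)Oc2ccc(CCC(=O)NCCCN(CCCCBr)S(=O)(=O)c3ccccc3[N+](=O)[O-])cc2O1 | intermediate
12 | N4,N9-bis(2-nitrophenylsulfonyl)kukoamine A bis(acetonide), the N1,N12-bis[3-(2,2-dimethyl-1,3-benzodioxol-5-yl)propanoyl]-N4,N9-bis(2-nitrophenylsulfonyl)spermine | CC1(C)Oc2ccc(CCC(=O)NCCCN(CCCCN(CCCNC(=O)CCc3ccc4OC(C)(C)Oc4c3)S(=O)(=O)c3ccccc3[N+](=O)[O-])S(=O)(=O)c3ccccc3[N+](=O)[O-])cc2O1 | intermediate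
13 | N4-(2-nitrophenylsulfonyl)kukoamine A bis(acetonide) (mono-nosyl diamine, not isolated) | CC1(C)Oc2ccc(CCC(=O)NCCCNCCCCN(CCCNC(=O)CCc3ccc4OC(C)(C)Oc4c3)S(=O)(=O)c3ccccc3[N+](=O)[O-])cc2O1 | intermediate
14 | kukoamine A bis(acetonide), N1,N12-bis[3-(2,2-dimethyl-1,3-benzodioxol-5-yl)propanoyl]spermine | CC1(C)Oc2ccc(CCC(=O)NCCCNCCCCNCCCNC(=O)CCc3ccc4OC(C)(C)Oc4c3)cc2O1 | intermediate
15 | kukoamine A mono(acetonide) (not isolated) | CC1(C)Oc2ccc(CCC(=O)NCCCNCCCCNCCCNC(=O)CCc3ccc(O)c(O)c3)cc2O1 | intermediate
16 | kukoamine A, N1,N12-bis[3-(3,4-dihydroxyphenyl)propanoyl]spermine (no stereocentre) | O=C(CCc1ccc(O)c(O)c1)NCCCNCCCCNCCCNC(=O)CCc1ccc(O)c(O)c1 | target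

**Step count**
- Total: 8 steps.
- Longest linear sequence: 7 steps (steps 1, 2, 3, 5, 6, 7, 8 from dihydrocaffeic acid); step 4 is a one-step side branch.

**Steps most likely to fail**

1. Step 6 (key step). The second displacement may lag behind the first, so that the mixture stalls at the mono-alkylated bromide 11, and base-induced loss of HBr from 11 may compete at 60 °C. The fallback sets out from 9 and brings in the C4 unit as an allylic dielectrophile. Treatment of 9 (2.1 equiv) with (E)-1,4-dibromobut-2-ene and K2CO3 in DMF at rt should pass through the mono-alkylated (E)-4-bromobut-2-enyl sulfonamide F1 to the (E)-but-2-ene-1,4-diyl bis(sulfonamide) F2. Both displacements are allylic and fast at room temperature. The C=C bond of F2 would then be saturated with diimide (TsNHNH2, NaOAc, DME/H2O, reflux), which spares the nitro groups, sulfonamides and ketals. The fallback comes back to the route at 12.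

2. Step 7. The polar secondary diamine may be lost on silica, and sulfur-containing by-products of the thiol may be carried into the last step. The fallback sets out from 12. The thiolate cleavage is run as before, but the crude diamine is not isolated: Boc2O is added to the same flask, which should give, through the mono(tert-butyl carbamate) F3, the neutral N4,N9-bis(tert-butoxycarbonyl)kukoamine A bis(acetonide) F4, readily purified by ordinary chromatography. In TFA/H2O (9:1) the carbamates should fall first, again through F3, regenerating the diamine as its salt in the flask. The fallback thus comes back to the route at 14, and the same acid carries on as in step 8 to 16.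

3. Step 4. Over-sulfonylation to the bis-sulfonamide and loss of the amphoteric mono-sulfonamide into the aqueous phase may leave little 7. The fallback sets out from ester 3 and reverses the order of the two N-functionalisations. Heating 3 in neat propane-1,3-diamine 5 (large excess, about 90 °C) should give by ester aminolysis the N-(3-aminopropyl)-3-(2,2-dimethyl-1,3-benzodioxol-5-yl)propanamide F5, a simple base that is freed from the volatile diamine by evaporation and extraction. Sulfonylation of its primary amine with 6 (Et3N, CH2Cl2, 0 °C) then bypasses steps 3 to 5 and comes back to the route at 9.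

**Further compounds**
F1 | step 6 | N-{3-[N-((E)-4-bromobut-2-enyl)-2-nitrophenylsulfonamido]propyl}-3-(2,2-dimethyl-1,3-benzodioxol-5-yl)propanamide | CC1(C)Oc2ccc(CCC(=O)NCCCN(C/C=C/CBr)S(=O)(=O)c3ccccc3[N+](=O)[O-])cc2O1
F2 | step 6 | (E)-6,7-didehydro-N4,N9-bis(2-nitrophenylsulfonyl)kukoamine A bis(acetonide) | CC1(C)Oc2ccc(CCC(=O)NCCCN(C/C=C/CN(CCCNC(=O)CCc3ccc4OC(C)(C)Oc4c3)S(=O)(=O)c3ccccc3[N+](=O)[O-])S(=O)(=O)c3ccccc3[N+](=O)[O-])cc2O1
F3 | step 7 | N4-(tert-butoxycarbonyl)kukoamine A bis(acetonide) | CC1(C)Oc2ccc(CCC(=O)NCCCNCCCCN(CCCNC(=O)CCc3ccc4OC(C)(C)Oc4c3)C(=O)OC(C)(C)C)cc2O1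
F4 | step 7 | N4,N9-bis(tert-butoxycarbonyl)kukoamine A bis(acetonide) | CC1(C)Oc2ccc(CCC(=O)NCCCN(CCCCN(CCCNC(=O)CCc3ccc4OC(C)(C)Oc4c3)C(=O)OC(C)(C)C)C(=O)OC(C)(C)C)cc2O1
F5 | step 4 | N-(3-aminopropyl)-3-(2,2-dimethyl-1,3-benzodioxol-5-yl)propanamide | CC1(C)Oc2ccc(CCC(=O)NCCCN)cc2O1
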